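# Proposed total synthesis of (6Z)-neomanoalide

## Retrosynthetic overview

1. The furanone is built last: its C4–CH2OH comes from a Stille hydroxymethylation of a tetronate triflate, and the 4-hydroxyfuranone ring from a Dieckmann closure of an α-acetoxy seven-membered lactone, whose opening also releases the (Z)-allylic CH2OH.
2. Key disconnection: the bond between furanone C5 and the side-chain CH2 (C1'), made by a [2,3]-Wittig ring expansion of the lithium enolate of a (5S)-5-alkyl-5-vinyl-1,4-dioxan-2-one to a 2-oxo-oxepin-3-olate; C5 is set by transfer from the tertiary ether carbon and the Z alkene by the ring.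
3. Enabling feature: the furanone ring oxygen, C5 and the side-chain atoms C1'–C2'=C3' form a homoallylic C–O array (the Wittig retron), and the hydroxymethyl oxygen on C3' sits cis to C1'; this lets furanone C4 (as a carboxyl carbon) and that oxygen be tied into one lactone that holds the carbanion carbon, the migrating oxygen and the allylic carbon in a single ring.
4. The dioxanone comes from a racemic 2-alkyl-2-vinyloxirane and methyl glycolate by a palladium-catalysed dynamic kinetic asymmetric etherification; the oxirane comes from dihydro-β-ionone by Horner–Wadsworth–Emmons olefination, allylic bromide, Weinreb amide, vinyl ketone and sulfonium ylide.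
5. Ring order: cyclohexene (bought) → oxirane → 1,4-dioxan-2-one → oxepin-2-one (temporary) → furan-2(5H)-one.

Key step: step 8

Assumption: in step 7 the (R,R)-configured bisphosphine ligand is taken to deliver the (S)-configured tertiary ether (priorities O > CH2OH > vinyl > alkyl), by analogy with additions of nitrogen and oxygen pronucleophiles to vinyloxiranes; if the sense proves opposite, the (S,S)-ligand is used and nothing else changes.

## Route

Step 1
Reactants: 1 dihydro-β-ionone [4-(2,6,6-trimethylcyclohex-1-en-1-yl)butan-2-one]; 2 triethyl phosphonoacetate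
Product: 3 ethyl (2E)-3-methyl-5-(2,6,6-trimethylcyclohex-1-en-1-yl)pent-2-enoate
Conditions: NaH, THF, 0 °C → reflux; minor Z isomer removed by chromatography
Reagents that add atoms: triethyl phosphonoacetate, CCOC(=O)CP(=O)(OCC)OCC
Why: The Horner–Wadsworth–Emmons olefination of the methyl ketone should favour the E enoate (ester trans to the larger chain), and the isomers are separable.

Step 2
Reactants: 3 ethyl (2E)-3-methyl-5-(2,6,6-trimethylcyclohex-1-en-1-yl)pent-2-enoate
Product: 4 (2E)-3-methyl-5-(2,6,6-trimethylcyclohex-1-en-1-yl)pent-2-en-1-ol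
Conditions: i-Bu2AlH, CH2Cl2, −78 °C → 0 °C; aqueous potassium sodium tartrate work-up
Reagents that add atoms: none
Why: The 1,2-reduction of the enoate by the aluminium hydride should give the allylic alcohol without touching the alkenes.

Step 3
Reactants: 4 (2E)-3-methyl-5-(2,6,6-trimethylcyclohex-1-en-1-yl)pent-2-en-1-ol; 5 phosphorus tribromide
Product: 6 2-[(3E)-5-bromo-3-methylpent-3-en-1-yl]-1,3,3-trimethylcyclohex-1-ene
Conditions: PBr3, cat. pyridine, Et2O, −10 °C; used crude
Reagents that add atoms: phosphorus tribromide, BrP(Br)Br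
Why: The SN2 displacement of the intermediate phosphite ester of a primary allylic alcohol at low temperature should give the bromide without allylic transposition.

Step 4
Reactants: 6 2-[(3E)-5-bromo-3-methylpent-3-en-1-yl]-1,3,3-trimethylcyclohex-1-ene; 7 N-methoxy-N-methylacetamide
Product: 8 (4E)-N-methoxy-N,5-dimethyl-7-(2,6,6-trimethylcyclohex-1-en-1-yl)hept-4-enamide
Conditions: LiN(i-Pr)2, THF, −78 °C; then 6, −78 °C → −20 °C
Reagents that add atoms: N-methoxy-N-methylacetamide, CC(=O)N(C)OC
Why: The amide enolate alkylation at the primary allylic bromide (SN2) should add the two-carbon unit and leave the E alkene untouched.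

Step 5
Reactants: 8 (4E)-N-methoxy-N,5-dimethyl-7-(2,6,6-trimethylcyclohex-1-en-1-yl)hept-4-enamide; 9 vinylmagnesium bromide
Product: 10 (6E)-7-methyl-9-(2,6,6-trimethylcyclohex-1-en-1-yl)nona-1,6-dien-3-one
Conditions: CH2=CHMgBr, THF, 0 °C; quench into cold 1 M HCl
Reagents that add atoms: vinylmagnesium bromide, C=C[Mg]Br
Why: In the Weinreb ketone synthesis the chelated tetrahedral intermediate prevents over-addition, and the acidic quench keeps the freed amine from adding to the enone.

Step 6
Reactants: 10 (6E)-7-methyl-9-(2,6,6-trimethylcyclohex-1-en-1-yl)nona-1,6-dien-3-one; 11 trimethylsulfonium iodide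
Product: 12 rac-2-ethenyl-2-[(3E)-4-methyl-6-(2,6,6-trimethylcyclohex-1-en-1-yl)hex-3-en-1-yl]oxirane
Conditions: Me3S+ I−, n-BuLi, THF, −10 °C; then 10, −78 °C → 0 °C
Reagents that add atoms: trimethylsulfonium iodide, C[S+](C)C.[I-]
Why: In the Corey–Chaykovsky epoxidation the unstabilised sulfonium ylide adds irreversibly 1,2 to the enone carbonyl and closes the oxirane; the racemate is wanted because the next step is enantioconvergent.

Step 7
Reactants: 12 rac-2-ethenyl-2-[(3E)-4-methyl-6-(2,6,6-trimethylcyclohex-1-en-1-yl)hex-3-en-1-yl]oxirane; 13 methyl glycolate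
Product: 15 (5S)-5-ethenyl-5-[(3E)-4-methyl-6-(2,6,6-trimethylcyclohex-1-en-1-yl)hex-3-en-1-yl]-1,4-dioxan-2-one, via hydroxy ester 14 (not isolated)
Conditions: Pd2(dba)3·CHCl3 (1 mol %), (1R,2R)-N,N'-bis[2-(diphenylphosphino)benzoyl]cyclohexane-1,2-diamine (3 mol %), BEt3 (2 mol %), CH2Cl2, rt; then pyridinium p-toluenesulfonate (cat.), toluene, 50 °C
Reagents that add atoms: methyl glycolate, COC(=O)CO
Why: In this palladium-catalysed dynamic kinetic asymmetric allylic etherification, zerovalent palladium opens both oxirane enantiomers to a π-allyl alkoxide that equilibrates its faces, and the boron-bound alcohol is delivered to the substituted terminus under ligand control, which sets the tertiary ether centre as S; the δ-hydroxy ester then lactonises with loss of methanol.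

Step 8
Reactants: 15 (5S)-5-ethenyl-5-[(3E)-4-methyl-6-(2,6,6-trimethylcyclohex-1-en-1-yl)hex-3-en-1-yl]-1,4-dioxan-2-one; 16 acetic anhydride
Product: 19 (3R)-6-[(3E)-4-methyl-6-(2,6,6-trimethylcyclohex-1-en-1-yl)hex-3-en-1-yl]-2-oxo-2,3,4,7-tetrahydrooxepin-3-yl acetate, via lithium enolate 17 (not isolated), via lithium alkoxide 18 (not isolated)
Conditions: LiN(SiMe3)2 (1.1 equiv), THF, −78 °C → −20 °C; then Ac2O, −78 °C → 0 °C
Reagents that add atoms: acetic anhydride, CC(=O)OC(C)=O
Why: Proposed new method: enolate 17 is a cyclic α-allyloxy ester enolate in which the carbanion carbon C3, the ether oxygen O4 and the tertiary allylic carbon C5 all lie in the six-membered ring, so an axial vinyl group on C5 can reach the enolate π-face through a five-membered envelope transition state (a bicyclo[3.2.1]-like array) and undergo a concerted suprafacial [2,3]-Wittig shift that forms C3–CH2 as O4–C5 breaks; the closest known reactions are the [2,3]-Wittig rearrangement of acyclic α-allyloxy ester enolates, the [2,3] ring expansions of 2-vinyl heterocycle ylides and the Ireland–Claisen ring contraction of 6-alkenyl-1,4-dioxan-2-ones. The seven-membered oxepinone is closed by ring expansion (six to seven atoms: the two vinyl carbons are inserted and O4 leaves the ring as the exocyclic alkoxide), not by an end-on cyclisation. The new stereocentre (C3 of the oxepinone, later C5 of the furanone) is controlled by C5 of 15: the bond can form only on the ring face that carries the vinyl group and the enolate is endocyclic, so there is no exo/endo choice and (5S) should give (3R). The step needs Z geometry at the new trisubstituted alkene, and this is secured because the alkene is born inside a seven-membered ring, where the ring CH2O and the new CH2 must be cis. It also needs the [2,3] shift to beat the [1,2] shift and enolate self-condensation, which low temperature, the single enolisable position (C5 is quaternary) and the weak tertiary allylic C–O bond should secure. Trapping alkoxide 18 with acetic anhydride installs the two carbons that become C2 and C3 of the furanone.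

Step 9
Reactants: 19 (3R)-6-[(3E)-4-methyl-6-(2,6,6-trimethylcyclohex-1-en-1-yl)hex-3-en-1-yl]-2-oxo-2,3,4,7-tetrahydrooxepin-3-yl acetate
Product: 20 (5R)-4-hydroxy-5-[(2Z,6E)-3-(hydroxymethyl)-7-methyl-9-(2,6,6-trimethylcyclohex-1-en-1-yl)nona-2,6-dien-1-yl]furan-2(5H)-one
Conditions: LiN(SiMe3)2 (2.2 equiv), THF, −78 °C → −30 °C, 19 added to the base; 1 M HCl work-up
Reagents that add atoms: none
Why: In this Dieckmann cyclisation the kinetically formed acetate enolate attacks the adjacent lactone carbonyl (five-membered ring closure) and the tetrahedral intermediate expels the allylic alkoxide, so the tetronic acid forms and the (Z)-allylic alcohol is released in one operation, with the stereocentre untouched.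

Step 10
Reactants: 20 (5R)-4-hydroxy-5-[(2Z,6E)-3-(hydroxymethyl)-7-methyl-9-(2,6,6-trimethylcyclohex-1-en-1-yl)nona-2,6-dien-1-yl]furan-2(5H)-one; 21 N-phenylbis(trifluoromethanesulfonimide)
Product: 22 (2R)-2-[(2Z,6E)-3-(hydroxymethyl)-7-methyl-9-(2,6,6-trimethylcyclohex-1-en-1-yl)nona-2,6-dien-1-yl]-5-oxo-2,5-dihydrofuran-3-yl trifluoromethanesulfonate
Conditions: PhNTf2, Et3N, CH2Cl2, 0 °C → rt
Reagents that add atoms: N-phenylbis(trifluoromethanesulfonimide), O=S(=O)(N(c1ccccc1)S(=O)(=O)C(F)(F)F)C(F)(F)F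
Why: In this enol triflate formation the acidic tetronate oxygen is sulfonylated by the mild triflimide under amine base, while the neutral primary allylic alcohol should not react.

Step 11
Reactants: 22 (2R)-2-[(2Z,6E)-3-(hydroxymethyl)-7-methyl-9-(2,6,6-trimethylcyclohex-1-en-1-yl)nona-2,6-dien-1-yl]-5-oxo-2,5-dihydrofuran-3-yl trifluoromethanesulfonate; 23 (tributylstannyl)methanol
Product: 24 (6Z)-neomanoalide [(5R)-4-(hydroxymethyl)-5-[(2Z,6E)-3-(hydroxymethyl)-7-methyl-9-(2,6,6-trimethylcyclohex-1-en-1-yl)nona-2,6-dien-1-yl]furan-2(5H)-one]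
Conditions: Pd(PPh3)4 (5 mol %), LiCl, 1,4-dioxane, 90 °C
Reagents that add atoms: (tributylstannyl)methanol, CCCC[Sn](CCCC)(CCCC)CO
Why: In this Stille coupling zerovalent palladium inserts into the electron-poor vinyl triflate, the hydroxymethyl group is transferred from tin in preference to butyl, and the neutral conditions leave the C5 stereocentre and both alkenes unchanged.

## Compound list

1 | dihydro-β-ionone, 4-(2,6,6-trimethylcyclohex-1-en-1-yl)butan-2-one | CC(=O)CCC1=C(C)CCCC1(C)C | starting material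
2 | triethyl phosphonoacetate | CCOC(=O)CP(=O)(OCC)OCC | starting material
3 | ethyl (2E)-3-methyl-5-(2,6,6-trimethylcyclohex-1-en-1-yl)pent-2-enoate | CCOC(=O)/C=C(\C)CCC1=C(C)CCCC1(C)C | intermediate
4 | (2E)-3-methyl-5-(2,6,6-trimethylcyclohex-1-en-1-yl)pent-2-en-1-ol | OC/C=C(\C)CCC1=C(C)CCCC1(C)C | intermediate
5 | phosphorus tribromide | BrP(Br)Br | starting material
6 | 2-[(3E)-5-bromo-3-methylpent-3-en-1-yl]-1,3,3-trimethylcyclohex-1-ene | BrC/C=C(\C)CCC1=C(C)CCCC1(C)C | intermediate
7 | N-methoxy-N-methylacetamide | CC(=O)N(C)OC | starting material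
8 | (4E)-N-methoxy-N,5-dimethyl-7-(2,6,6-trimethylcyclohex-1-en-1-yl)hept-4-enamide | CON(C)C(=O)CC/C=C(\C)CCC1=C(C)CCCC1(C)C | intermediate
9 | vinylmagnesium bromide | C=C[Mg]Br | starting material
10 | (6E)-7-methyl-9-(2,6,6-trimethylcyclohex-1-en-1-yl)nona-1,6-dien-3-one | C=CC(=O)CC/C=C(\C)CCC1=C(C)CCCC1(C)C | intermediate
11 | trimethylsulfonium iodide | C[S+](C)C.[I-] | starting material
12 | rac-2-ethenyl-2-[(3E)-4-methyl-6-(2,6,6-trimethylcyclohex-1-en-1-yl)hex-3-en-1-yl]oxirane | C=CC1(CC/C=C(\C)CCC2=C(C)CCCC2(C)C)CO1 | intermediate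
13 | methyl glycolate (methyl 2-hydroxyacetate) | COC(=O)CO | starting material
14 | methyl 2-{[(3S,6E)-3-(hydroxymethyl)-7-methyl-9-(2,6,6-trimethylcyclohex-1-en-1-yl)nona-1,6-dien-3-yl]oxy}acetate (formed in the flask) | COC(=O)CO[C@](CO)(C=C)CC/C=C(\C)CCC1=C(C)CCCC1(C)C | intermediate
15 | (5S)-5-ethenyl-5-[(3E)-4-methyl-6-(2,6,6-trimethylcyclohex-1-en-1-yl)hex-3-en-1-yl]-1,4-dioxan-2-one | O=C1CO[C@](C=C)(CC/C=C(\C)CCC2=C(C)CCCC2(C)C)CO1 | intermediate
16 | acetic anhydride | CC(=O)OC(C)=O | starting material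
17 | lithium (5S)-5-ethenyl-5-[(3E)-4-methyl-6-(2,6,6-trimethylcyclohex-1-en-1-yl)hex-3-en-1-yl]-5,6-dihydro-1,4-dioxin-2-olate (formed in the flask) | [Li+].[O-]C1=CO[C@](C=C)(CC/C=C(\C)CCC2=C(C)CCCC2(C)C)CO1 | intermediate
18 | lithium (3R)-6-[(3E)-4-methyl-6-(2,6,6-trimethylcyclohex-1-en-1-yl)hex-3-en-1-yl]-2-oxo-2,3,4,7-tetrahydrooxepin-3-olate (formed in the flask) | [Li+].[O-][C@@H]1CC=C(CC/C=C(\C)CCC2=C(C)CCCC2(C)C)COC1=O | intermediate
19 | (3R)-6-[(3E)-4-methyl-6-(2,6,6-trimethylcyclohex-1-en-1-yl)hex-3-en-1-yl]-2-oxo-2,3,4,7-tetrahydrooxepin-3-yl acetate | CC(=O)O[C@@H]1CC=C(CC/C=C(\C)CCC2=C(C)CCCC2(C)C)COC1=O | intermediate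
20 | (5R)-4-hydroxy-5-[(2Z,6E)-3-(hydroxymethyl)-7-methyl-9-(2,6,6-trimethylcyclohex-1-en-1-yl)nona-2,6-dien-1-yl]furan-2(5H)-one | OC1=CC(=O)O[C@@H]1C/C=C(\CO)CC/C=C(\C)CCC2=C(C)CCCC2(C)C | intermediate
21 | N-phenylbis(trifluoromethanesulfonimide) | O=S(=O)(N(c1ccccc1)S(=O)(=O)C(F)(F)F)C(F)(F)F | starting material
22 | (2R)-2-[(2Z,6E)-3-(hydroxymethyl)-7-methyl-9-(2,6,6-trimethylcyclohex-1-en-1-yl)nona-2,6-dien-1-yl]-5-oxo-2,5-dihydrofuran-3-yl trifluoromethanesulfonate | FC(F)(F)S(=O)(=O)OC1=CC(=O)O[C@@H]1C/C=C(\CO)CC/C=C(\C)CCC2=C(C)CCCC2(C)C | intermediate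
23 | (tributylstannyl)methanol | CCCC[Sn](CCCC)(CCCC)CO | starting material
24 | (6Z)-neomanoalide, (5R)-4-(hydroxymethyl)-5-[(2Z,6E)-3-(hydroxymethyl)-7-methyl-9-(2,6,6-trimethylcyclohex-1-en-1-yl)nona-2,6-dien-1-yl]furan-2(5H)-one | OCC1=CC(=O)O[C@@H]1C/C=C(\CO)CC/C=C(\C)CCC2=C(C)CCCC2(C)C | target

## Step count and risks

Total step count: 11. Longest linear sequence: 11 steps (from dihydro-β-ionone 1 to 24).

Steps most likely to fail:

1. Step 8 (Proposed new method). The enolate may be consumed by a [1,2] shift, by self-condensation or by eliminative ring opening before the [2,3] shift takes place. The fallback uses known chemistry, sets out from bromide 6 and comes back at 19; it forms the alkene instead of the C5–CH2 bond and takes the stereocentre from the chiral pool. Bromide 6 is alkylated with the dianion of 2-methylprop-2-en-1-ol (n-BuLi, TMEDA, Et2O) to give (5E)-6-methyl-2-methylidene-8-(2,6,6-trimethylcyclohex-1-en-1-yl)oct-5-en-1-ol F1. Commercial D-allylglycine is diazotised (NaNO2, aqueous H2SO4, net retention) to (2R)-2-hydroxypent-4-enoic acid F2, which is acetylated (acetyl chloride) to (2R)-2-(acetyloxy)pent-4-enoic acid F3. Carbodiimide esterification of F1 with F3 (dicyclohexylcarbodiimide, cat. DMAP, CH2Cl2, 0 °C) gives (5E)-6-methyl-2-methylidene-8-(2,6,6-trimethylcyclohex-1-en-1-yl)oct-5-en-1-yl (2R)-2-(acetyloxy)pent-4-enoate F4. Ring-closing metathesis of F4 with second-generation Grubbs catalyst, (H2IMes)(PCy3)Cl2Ru=CHPh, in dilute CH2Cl2 at reflux closes the seven-membered lactone 19 with loss of ethene, and the ring again fixes the Z alkene.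

2. Step 7. The ester-bearing alcohol may be delivered poorly by the boron co-catalyst, which would erode enantioselectivity or let the nucleophile attack the unsubstituted allyl terminus. The fallback sets out from oxirane 12 and comes back at 15; the asymmetric step uses hydrogen carbonate as the oxygen nucleophile and the glycolate arm is attached afterwards. Oxirane 12 with NaHCO3 in CH2Cl2–water under the same palladium–ligand–BEt3 system should give (2S)-2-[(3E)-4-methyl-6-(2,6,6-trimethylcyclohex-1-en-1-yl)hex-3-en-1-yl]but-3-ene-1,2-diol F5. Selective primary etherification (NaH, 4-methoxybenzyl chloride, 0 °C) gives (2S)-1-[(4-methoxybenzyl)oxy]-2-[(3E)-4-methyl-6-(2,6,6-trimethylcyclohex-1-en-1-yl)hex-3-en-1-yl]but-3-en-2-ol F6. Williamson etherification of the tertiary alkoxide (NaH, bromoacetic acid, THF–DMF) gives 2-{[(3S,6E)-3-{[(4-methoxybenzyl)oxy]methyl}-7-methyl-9-(2,6,6-trimethylcyclohex-1-en-1-yl)nona-1,6-dien-3-yl]oxy}acetic acid F7. Oxidative debenzylation (DDQ, CH2Cl2–water) gives 2-{[(3S,6E)-3-(hydroxymethyl)-7-methyl-9-(2,6,6-trimethylcyclohex-1-en-1-yl)nona-1,6-dien-3-yl]oxy}acetic acid F8, and carbodiimide lactonisation of F8 gives 15.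

3. Step 9. The base may remove the ring proton next to the acetoxy group instead of an acetyl proton, which would scramble the only stereocentre or divert the material. The fallback sets out from 15 and comes back at 20; it uses a doubly activated acyl unit so that only a weak base is needed. Step 8 is run as described, but alkoxide 18 is trapped with allyl 3-chloro-3-oxopropanoate to give prop-2-en-1-yl (3R)-6-[(3E)-4-methyl-6-(2,6,6-trimethylcyclohex-1-en-1-yl)hex-3-en-1-yl]-2-oxo-2,3,4,7-tetrahydrooxepin-3-yl propanedioate F9. Dieckmann cyclisation of the malonate with DBU (THF, 0 °C → rt) gives prop-2-en-1-yl (5R)-4-hydroxy-5-[(2Z,6E)-3-(hydroxymethyl)-7-methyl-9-(2,6,6-trimethylcyclohex-1-en-1-yl)nona-2,6-dien-1-yl]-2-oxo-2,5-dihydrofuran-3-carboxylate F10. Deallylation and decarboxylation of F10 with Pd(PPh3)4 and morpholine (THF, rt) gives 20.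

## Further compounds

F1 | step 8 | (5E)-6-methyl-2-methylidene-8-(2,6,6-trimethylcyclohex-1-en-1-yl)oct-5-en-1-ol | C=C(CO)CC/C=C(\C)CCC1=C(C)CCCC1(C)C
F2 | step 8 | (2R)-2-hydroxypent-4-enoic acid | O[C@H](CC=C)C(O)=O
F3 | step 8 | (2R)-2-(acetyloxy)pent-4-enoic acid | CC(=O)O[C@H](CC=C)C(O)=O
F4 | step 8 | (5E)-6-methyl-2-methylidene-8-(2,6,6-trimethylcyclohex-1-en-1-yl)oct-5-en-1-yl (2R)-2-(acetyloxy)pent-4-enoate | CC(=O)O[C@H](CC=C)C(=O)OCC(=C)CC/C=C(\C)CCC1=C(C)CCCC1(C)C
F5 | step 7 | (2S)-2-[(3E)-4-methyl-6-(2,6,6-trimethylcyclohex-1-en-1-yl)hex-3-en-1-yl]but-3-ene-1,2-diol | OC[C@@](O)(C=C)CC/C=C(\C)CCC1=C(C)CCCC1(C)C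
F6 | step 7 | (2S)-1-[(4-methoxybenzyl)oxy]-2-[(3E)-4-methyl-6-(2,6,6-trimethylcyclohex-1-en-1-yl)hex-3-en-1-yl]but-3-en-2-ol | COc1ccc(COC[C@@](O)(C=C)CC/C=C(\C)CCC2=C(C)CCCC2(C)C)cc1
F7 | step 7 | 2-{[(3S,6E)-3-{[(4-methoxybenzyl)oxy]methyl}-7-methyl-9-(2,6,6-trimethylcyclohex-1-en-1-yl)nona-1,6-dien-3-yl]oxy}acetic acid | OC(=O)CO[C@](COCc1ccc(OC)cc1)(C=C)CC/C=C(\C)CCC2=C(C)CCCC2(C)C
F8 | step 7 | 2-{[(3S,6E)-3-(hydroxymethyl)-7-methyl-9-(2,6,6-trimethylcyclohex-1-en-1-yl)nona-1,6-dien-3-yl]oxy}acetic acid | OC(=O)CO[C@](CO)(C=C)CC/C=C(\C)CCC1=C(C)CCCC1(C)C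
F9 | step 9 | prop-2-en-1-yl (3R)-6-[(3E)-4-methyl-6-(2,6,6-trimethylcyclohex-1-en-1-yl)hex-3-en-1-yl]-2-oxo-2,3,4,7-tetrahydrooxepin-3-yl propanedioate | C=CCOC(=O)CC(=O)O[C@@H]1CC=C(CC/C=C(\C)CCC2=C(C)CCCC2(C)C)COC1=O
F10 | step 9 | prop-2-en-1-yl (5R)-4-hydroxy-5-[(2Z,6E)-3-(hydroxymethyl)-7-methyl-9-(2,6,6-trimethylcyclohex-1-en-1-yl)nona-2,6-dien-1-yl]-2-oxo-2,5-dihydrofuran-3-carboxylate | C=CCOC(=O)C1=C(O)[C@@H](C/C=C(\CO)CC/C=C(\C)CCC2=C(C)CCCC2(C)C)OC1=O
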